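**Assumptions (one line):** Phloroacetophenone (**5**) is bought as its commercial monohydrate, the target is (2S) by CIP analysis of the given SMILES, and the pseudoenantiomer of the 9-amino-epi-cinchona squaramide **7** that gives the (2S) sense of induction is fixed in a first screen.

## Retrosynthetic overview
- Target **1** is the 6,8-diprenyl-5,7,3′,5′-tetrahydroxy-(2S)-flavanone. Only the C ring has to be built, and it is closed last.
- The C ring forms by enantioselective 6-endo oxa-Michael cyclization of chalcone **2**. Its two ortho-phenols are equivalent, so this step desymmetrizes **2** and sets C2.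
- **2** comes from Claisen–Schmidt condensation of 3′,5′-diprenylphloroacetophenone **3** with 3,5-dihydroxybenzaldehyde **4**.
- **3** comes from double C-prenylation of phloroacetophenone **5** with prenyl bromide **6**. Only C3 and C5 of **5** are free, so the regiochemistry is fixed.
- Both aryl rings come from cheap phloroglucinol-type feedstocks. No protecting groups are used, and the cyclization is catalysed by cinchona-squaramide **7**.

## Route

**Step 1**
Reactants: **5** 2′,4′,6′-trihydroxyacetophenone; **6** prenyl bromide (1-bromo-3-methylbut-2-ene)
Product: **3** 2′,4′,6′-trihydroxy-3′,5′-bis(3-methylbut-2-enyl)acetophenone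
Conditions: **6** (2.1 equiv), KOH (4.5 equiv), MeOH/H2O, 0 °C → rt, 3 h, N2
Reagents that add atoms: prenyl bromide, CC(C)=CCBr
Why: The phloroglucinol-type phenolate is alkylated at carbon (phenolate C-alkylation, Friedel–Crafts-type), and only C3 and C5 are open, so the bis-C-prenyl product has the required 6,8-pattern after cyclization. Limiting prenyl bromide and running cold in aqueous methanol minimize O-prenylation and over-alkylation. No stereocenter is formed.

**Step 2**
Reactants: **3**; **4** 3,5-dihydroxybenzaldehyde
Product: **2** (E)-1-[2,4,6-trihydroxy-3,5-bis(3-methylbut-2-enyl)phenyl]-3-(3,5-dihydroxyphenyl)prop-2-en-1-one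
Conditions: KOH (8 equiv), EtOH/H2O, 50 °C, 24 h, N2; then cold 1 M HCl to pH ≈ 4 at 0 °C; extract and use immediately
Reagents that add atoms: none (**4** is a reactant; only water is lost)
Why: Claisen–Schmidt aldol condensation through the polyphenolate gives the thermodynamic E-enone. The phenolate form resists cyclization in base, and the cold, mild acidification avoids premature racemic ring closure and acid-induced prenyl cyclization.

**Step 3**
Reactants: **2**; catalyst **7** (quinine- or quinidine-derived 9-amino-9-deoxy-epi squaramide, using the pseudoenantiomer that gives **1**)
Product: **1** (2S)-5,7-dihydroxy-2-(3,5-dihydroxyphenyl)-6,8-bis(3-methylbut-2-enyl)chroman-4-one (target)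
Conditions: **7** (10 mol %), toluene/THF 9:1 (0.02 M), 10 °C, 96 h; direct load onto neutral silica for chromatography
Reagents that add atoms: none (**7** is a catalyst; the step is an isomerization)
Why: Proposed new method: the squaramide N–H groups of the bifunctional catalyst should bind the enone carbonyl, while the free quinuclidine nitrogen acts as a general base and H-bond acceptor for one of the two equivalent ortho-phenols, so that 6-endo-trig O-attack occurs on one enantiotopic face of the enone and fixes C2 as (S) in a desymmetrizing oxa-Michael cyclization; the closest known reaction is the cinchona thiourea/squaramide-catalysed intramolecular oxa-Michael cyclization of 2′-hydroxychalcones to flavanones, here extended to an unprotected, electron-rich diprenylated polyphenol. Prenyl alkenes and free phenols are untouched under these mild, non-acidic conditions. The product is stabilized by its 5-OH···O=C hydrogen bond, and C2 is not touched afterwards, although prolonged time or added base would erode ee by retro-Michael ring opening.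

## Compound list
1 | (2S)-5,7-dihydroxy-2-(3,5-dihydroxyphenyl)-6,8-bis(3-methylbut-2-enyl)chroman-4-one | CC(C)=CCc1c(O)c(CC=C(C)C)c2c(c1O)C(=O)C[C@@H](c1cc(O)cc(O)c1)O2 | target
2 | (E)-2′,4′,6′,3,5-pentahydroxy-3′,5′-diprenylchalcone | CC(C)=CCc1c(O)c(CC=C(C)C)c(O)c(C(=O)/C=C/c2cc(O)cc(O)c2)c1O | intermediate
3 | 2′,4′,6′-trihydroxy-3′,5′-diprenylacetophenone | CC(C)=CCc1c(O)c(CC=C(C)C)c(O)c(C(C)=O)c1O | intermediate
4 | 3,5-dihydroxybenzaldehyde | O=Cc1cc(O)cc(O)c1 | starting material
5 | 2′,4′,6′-trihydroxyacetophenone (phloroacetophenone) | CC(=O)c1c(O)cc(O)cc1O | starting material
6 | prenyl bromide | CC(C)=CCBr | starting material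
7 | quinine- or quinidine-derived 9-amino-9-deoxy-epi squaramide bearing a 3,5-bis(CF3)phenyl group (commercial organocatalyst, drawn without its configuration) | COc1ccc2nccc(C(NC5=C(Nc4cc(C(F)(F)F)cc(C(F)(F)F)c4)C(=O)C5=O)C3CC4CCN3CC4C=C)c2c1 | starting material (catalyst)

**Total steps:** 3. **Longest linear sequence:** 3 (5 → 3 → 2 → 1).

## Three steps most likely to fail
1. **Step 3 (enantioselectivity).** The racemic background cyclization of the free polyphenol and retro-Michael erosion may lower ee. Fallback: enzymatic cyclization of **2** with recombinant chalcone isomerase in pH 7.5 buffer, which gives (2S)-flavanones by a different mechanism.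
2. **Step 1 (selectivity and yield).** The reaction may give mixtures of mono-, tri- and O-prenylated products, so the yield of **3** is likely to be modest (about 25–35%). Fallback: reverse the bond-forming order by bis-C-prenylating phloroglucinol first, separating the 2,4-diprenyl isomer, then installing the acetyl group by BF3·OEt2/AcOH acylation to give **3**.
3. **Step 2 (Claisen–Schmidt on a free polyphenol).** The aldehyde phenolate is a poor electrophile, which may cause low conversion or partial cyclization. Fallback: protect **4** as its bis-MOM ether, condense under the same base, cyclize asymmetrically as in step 3, then remove the MOM groups with mild acid (PPTS, t-BuOH/H2O).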